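The numbers in the tables stem from a simulated flask on assumed constants, and the scatter is random.

A crossover concentration q = 7.54 mM, the level of L at which X goes equally to Z and to J, is the reading on which this reckoning rests.

| setting | eta | theta | flask |
|---|---|---|---|
| X | 0.029 M | 0.12 M | 0.058 M |
| D | 9.6 mM (held) | 9.6 mM (held) | 9.6 mM (held) |
| L | 0.058 M | 0.058 M | 0.0580 M |
| remark | run made earlier | run made earlier |  |
| time |  |  | 2.5 min |

| run | time / s | Z / % |
|---|---|---|
| eta | 10.0 | 3.6 |
| eta | 20.0 | 6.4 |
| eta | 30.0 | 8.0 |
| eta | 60.0 | 11.1 |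
| eta | 120 | 14.5 |
| theta | 10.0 | 2.8 |
| theta | 30.0 | 9.0 |
| theta | 60.0 | 13.5 |
| theta | 80.0 | 17.2 |
| theta | 120 | 21.3 |

(readings scatter by 0.5 percentage points)

* Z at 2.5 min, in percent of the X charged
* concentration of G in solution at 2.5 min, in percent of saturation

- percent here means X units held: one E counts as two
- at the start none of G is dissolved
- the analysis behind the earlier runs scatters by 0.5 percentage points, standard deviation
- on the list of suspects stand: D <-> G; X + Z -> E; X + L -> J; X + G <-> Z

With G saturated, X + G → Z is pseudo-first-order with constant k_Z, and X + L → J has constant k_L. So q = k_Z/k_L is a selectivity factor, and with L_c the charged L: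

d[Z]/d[J] = q/[L], so [Z] = q ln(L_c/[L])

If the eta charge not found as Z at 120 s has each taken one L, [L] stands at 33.2 mM there, which gives q. Eta's first reading gives k_Z ≈ 0.00360 s⁻¹, so k_L ≈ 0.477 M⁻¹ s⁻¹.

The flask is now built up, with c = 0.0580 M for both charges and t = 2.5 min. The main step by itself gives:

[L] = c/(1 + k_L c t) = 11.3 mM

Adding Z through the rule gives 21.3%. But making Z also uses X, so [X] = [L] − [Z], and the end of X comes at w = q ln(c/w), which by substitution is 12.1 mM, or 20.9%. That is the upper end. Holding [Z] at w from the start slows L too much and gives the lower end: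

[L] = w/(1 − (1 − w/c) exp(−k_L w t)), so Z = 15.1%

Joined, the ends give about 18.0%. X + Z → E and the way back from Z are not sized here, and saturation of G is assumed, not reckoned.

The forecast gives 18.3% and 96%: “so G is nearly saturated”.

The flask gives 17.0% of Z, with G at 99.9% of saturation.

    D ⇌ G, rate k1*(csat - [G]) (kL = 1.30 s⁻¹)
    X + Z → E (k = 0.0290 M⁻¹ s⁻¹)
    X + L → J (k = 0.570 M⁻¹ s⁻¹)
    X + G ⇌ Z (K = 1100 M⁻¹, k = 0.470 M⁻¹ s⁻¹)

An L charge of 0.0430 M or 0.0796 M moves y by 5 points, which is the kind of run that would part from the forecast. With 25% of L left, q gives 17.9% of Z made, and the flask shows 17.6% made, its Z plus the one Z that went into each E, since E is counted in X units, two to each E. The same flask read at 1.0 min has 37.6% of L left, so q gives 12.7%; it holds 12.4% of Z and 0.607% of E, which on the same count makes 12.7% of Z made.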